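**Plan**
- Cut 1: break C1–C8a of the tetralin, return one H of C4H2 to that arene carbon, and re-bond C1 to C4. This gives the all-trans, C2-symmetric 1,2-bis(syringyl)-3,4-bis(hydroxymethyl)cyclobutane, the head-to-head [2+2] dimer of sinapyl alcohol and a constitutional isomer (C22H28O8) of the target.
- Enabling feature: the tetralin ring is C1–C2–C3–C4 (the four cyclobutane carbons) plus C4a/C8a, which are the ipso and ortho carbons of one syringyl substituent. In the dimer this aromatic C=C lies next to the four-membered ring (an aryl "vinylcyclobutane"), and the C1–C4 bond is strained, doubly benzylic and flanked by two p-hydroxyaryl donors.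
- Cut 2: break the two cyclobutane bonds C1–C4 and C2–C3 ([2+2]). This leads back to two sinapate units held on a C2-symmetric chiral diol.
- Forward order: O-acetylation, double esterification, intramolecular [2+2] (cyclobutane ring), LiAlH4 (tether and acetates removed), acid-induced two-atom ring expansion (tetralin ring, last step).
- Stereochemistry: the C2/C3 trans pair and its absolute sense come from the tether-controlled photocycloaddition, where diastereomers can be separated. C1 is set in the key step by 1,2-induction from C2. The two aryl-bearing cyclobutane centres are erased, so epimers at those carbons converge.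

Key step: step 5

The enantiomer of diol 3 that induces the (R,R) configuration at the two ester-bearing cyclobutane carbons is the one used; both enantiomers are equally available.
Numbering remark: the Why lines use lignan numbering. C7/C7' are the aryl-bearing carbons, C8/C8' the adjacent carbons, C9/C9' their CH2O or C(=O)O carbons, and C1–C6 the aromatic carbons. Target C1, C2, C3, C4 correspond to C7', C8', C8, C7.

Step 1
Reactants: 1 sinapic acid
Product: 2 (E)-4-O-acetylsinapic acid
Conditions: Ac2O, pyridine, rt; aqueous work-up
Reagents that add atoms: acetic anhydride, CC(=O)OC(C)=O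
Why: Phenol O-acetylation masks the easily oxidised phenol against electron transfer in step 3, and the acetate is chosen because the reduction in step 4 removes it without an extra step.

Step 2
Reactants: 2 (E)-4-O-acetylsinapic acid (2 equiv); 3 trans-2,2-dimethyl-1,3-dioxolane-4,5-dimethanol (the enantiomer that furnishes the (1R,2R,3S,4S) cyclobutane in step 3)
Product: 4 bis[(E)-4-O-acetylsinapate] of diol 3
Conditions: DCC, DMAP (cat.), CH2Cl2, 0 °C to rt
Reagents that add atoms: none
Why: Steglich esterification of two unhindered primary alcohols under neutral conditions should leave the acetonide, the aryl acetates and the two dioxolane stereocentres untouched.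

Step 3
Reactants: 4 bis[(E)-4-O-acetylsinapate] of diol 3
Product: 5 ten-membered dilactone of diol 3 with (1R,2R,3S,4S)-3,4-bis(4-acetoxy-3,5-dimethoxyphenyl)cyclobutane-1,2-dicarboxylic acid (all-trans, δ-truxinate type)
Conditions: [Ir{dF(CF3)ppy}2(dtbbpy)]PF6 (1 mol %), degassed MeCN (5 mM), blue LEDs, rt
Reagents that add atoms: none
Why: This is an intramolecular triplet-sensitised [2+2] photocycloaddition of a tethered dicinnamate, a known route from dicinnamates of chiral diols to optically active δ-truxinates, in which energy transfer, C8–C8' bonding to the bis-benzylic 1,4-diradical and closure should give the all-trans head-to-head cyclobutane, the ester tether enforcing head-to-head regiochemistry and the C2-symmetric dioxolane choosing the alkene faces that meet and so setting C8/C8' (trans, R,R), while diastereomeric cycloadducts are removed by chromatography or crystallisation.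

Step 4
Reactants: 5 macrocyclic δ-truxinate dilactone
Product: 6 [(1R,2R,3S,4S)-3,4-bis(4-hydroxy-3,5-dimethoxyphenyl)cyclobutane-1,2-diyl]dimethanol
Conditions: LiAlH4 (excess), THF, 0 °C to rt; aq. Rochelle salt, then pH 6
Reagents that add atoms: none
Why: LiAlH4 ester reduction cleaves both alkyl ester links and both aryl acetates in one operation, which releases the auxiliary diol, frees both phenols and creates both CH2OH groups without touching the four ring stereocentres.

Step 5
Reactants: 6 [(1R,2R,3S,4S)-3,4-bis(4-hydroxy-3,5-dimethoxyphenyl)cyclobutane-1,2-diyl]dimethanol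
Product: 9 (1S,2R,3R)-lyoniresinol (target), via ring-opened p-quinone methide 7 (not isolated), via 5,5'-dimethoxylariciresinol 8 (not isolated)
Conditions: TfOH (20 mol %), HFIP (0.01 M), Ar, 40 °C; then aq. NaHCO3
Reagents that add atoms: none
Why: Proposed new method: C-protonation of one syringyl ring of C2-symmetric 6 at C2/C6 (ortho and para to OMe) puts cationic character on its ipso carbon C1, making a cyclobutylcarbinyl cation whose aligned, strained (about 26 kcal/mol) and doubly benzylic C7–C7' σ bond fragments toward the other p-hydroxyaryl donor, and proton shuffling rearomatises the first ring so that C7 ends as ArCH2 and C7' as the p-hydroxybenzyl cation, drawn in neutral form as quinone methide 7. Arene carbon C6 next to the new CH2 then attacks C7' in a Friedel–Crafts 6-exo-trig closure (the only ring closed), so the four cyclobutane carbons plus C1 and C6 of one aryl substituent become the tetralin ring, which is a net [1,3]-shift of C7' from C7 to C6 followed by tautomerisation with no atom gained or lost. The closest known reaction types are the TfOH/HFIP ring-opening hydroarylation of arylcyclopropanes, the heteroaryl-vinylcyclobutane-to-cyclohexene rearrangement of C2-symmetric 1,2-bis(2-aminoimidazolyl)cyclobutanes, and the acid isomerisation of 7,9'-epoxylignans to aryltetralins, and the last of these is why 5-exo O-capture of 7 to tetrahydrofuran 8 should be only a reversible reservoir. The single new stereocentre C1 (C7') is controlled by the adjacent C8' centre, because closure through a half-chair with the aryl group and both CH2OH groups pseudo-equatorial gives the 1,2-trans isomer, which is also the thermodynamic one, and since both aryl-bearing cyclobutane centres are erased any epimer of 6 at those carbons would converge on 9. The step needs cleavage of C7–C7' only (no other ring bond can release a donor-stabilised cation), has no regiochemical choice (the two halves of 6 are homotopic and C2/C6 of the attacking ring are equivalent), and needs retention at C8/C8', which is secured because the C7 terminus becomes a closed-shell CH2 after protonation, so the cycloreversion typical of diradical or radical-cation openings of such cyclobutanes has no driving force. High dilution in non-nucleophilic, cation-stabilising HFIP should suppress intermolecular alkylation.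

**Compound list**
1 | sinapic acid, (E)-3-(4-hydroxy-3,5-dimethoxyphenyl)prop-2-enoic acid | COc1cc(/C=C/C(=O)O)cc(OC)c1O | starting material
2 | (E)-4-O-acetylsinapic acid | COc1cc(/C=C/C(=O)O)cc(OC)c1OC(C)=O | intermediate
3 | trans-2,2-dimethyl-1,3-dioxolane-4,5-dimethanol (2,3-O-isopropylidenethreitol; one enantiomer, its two centres drawn without stereodescriptors here and in 4 and 5) | CC1(C)OC(CO)C(CO)O1 | starting material
4 | bis[(E)-4-O-acetylsinapate] of diol 3 | CC(=O)Oc1c(OC)cc(/C=C/C(=O)OCC2OC(C)(C)OC2COC(=O)/C=C/c2cc(OC)c(OC(C)=O)c(OC)c2)cc1OC | intermediate
5 | ten-membered dilactone of diol 3 with (1R,2R,3S,4S)-3,4-bis(4-acetoxy-3,5-dimethoxyphenyl)cyclobutane-1,2-dicarboxylic acid | O=C1OCC2OC(C)(C)OC2COC(=O)[C@H]3[C@H]1[C@@H](c4cc(OC)c(OC(C)=O)c(OC)c4)[C@@H]3c5cc(OC)c(OC(C)=O)c(OC)c5 | intermediate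
6 | [(1R,2R,3S,4S)-3,4-bis(4-hydroxy-3,5-dimethoxyphenyl)cyclobutane-1,2-diyl]dimethanol | OC[C@H]1[C@H](CO)[C@@H](c2cc(OC)c(O)c(OC)c2)[C@@H]1c3cc(OC)c(O)c(OC)c3 | intermediate
7 | (8R,8'R) ring-opened p-quinone methide, 4-[(2R,3R)-4-(4-hydroxy-3,5-dimethoxyphenyl)-2,3-bis(hydroxymethyl)butylidene]-2,6-dimethoxycyclohexa-2,5-dien-1-one | COC1=CC(=C[C@@H](CO)[C@H](CO)Cc2cc(OC)c(O)c(OC)c2)C=C(OC)C1=O | intermediate (not isolated)
8 | 5,5'-dimethoxylariciresinol, 4-{[(3R,4R,5S)-5-(4-hydroxy-3,5-dimethoxyphenyl)-4-(hydroxymethyl)oxolan-3-yl]methyl}-2,6-dimethoxyphenol | OC[C@H]1[C@@H](Cc2cc(OC)c(O)c(OC)c2)CO[C@@H]1c3cc(OC)c(O)c(OC)c3 | intermediate (not isolated)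
9 | (1S,2R,3R)-lyoniresinol | COc1cc([C@H]2c3c(cc(OC)c(O)c3OC)C[C@@H](CO)[C@@H]2CO)cc(OC)c1O | target

Total step count: 5. Longest linear sequence: 5 (1 → 2 → 4 → 5 → 6 → 9).

**Steps most likely to fail**

Step 5 (Proposed new method). The C7–C7' bond may resist protonolysis below the temperature at which the polyol is dehydrated or alkylated intermolecularly. The opened cation may also fragment further to monomeric cinnamyl units. The fallback uses known chemistry and sets out from 6.
- Two-electron oxidation of the bisphenol (Ag2O, CH2Cl2, or FeCl3·6H2O, acetone) is the known oxidative ring opening of 1,2-bis(4-hydroxyaryl)cyclobutanes to bis-quinone methides. With double 5-exo capture by the two CH2OH groups it should give (7S,7'S,8R,8'R)-syringaresinol F1.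
- Controlled hydrogenolysis of one benzylic C–O bond (H2, Pd/C, EtOH) should give 8, where the route is rejoined.
- Compound 8 is carried to 9 with TFA in CH2Cl2, the established epoxylignan-to-aryltetralin isomerisation.

Step 3. Facial selectivity of the tether may be poor, unproductive E/Z isomerisation may dominate, or intermolecular oligomerisation may compete with closure of the ten-membered ring. The fallback replaces auxiliary control by resolution and sets out from 2.
- Steglich esterification with methanol should give methyl (E)-4-O-acetylsinapate F2.
- Intermolecular triplet-sensitised head-to-head photodimerisation in concentrated solution should give racemic dimethyl δ-truxinate F3.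
- LiAlH4 reduction as in step 4 should give 6 together with the mirror-image tetraol F4.
- Preparative chromatography on a chiral stationary phase separates the two, and the route is rejoined at 6.

Step 4. Insoluble aluminium phenoxide/alkoxide aggregates may stop the reduction before all four ester groups are consumed, and the polar tetraol may be lost on the aluminium salts. The fallback separates auxiliary removal from reduction and sets out from 5.
- Transesterification (K2CO3, MeOH, rt) removes the tether and both acetates. It should give the dimethyl ester bisphenol F5, in which the all-trans arrangement is the stable one.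
- DIBAL-H in THF/CH2Cl2 at −78 °C to 0 °C reduces F5, and the route is rejoined at 6.

**Further compounds**
F1 | step 5 | (7S,7'S,8R,8'R)-syringaresinol | COc1cc([C@H]2OC[C@H]3[C@@H]2CO[C@@H]3c2cc(OC)c(O)c(OC)c2)cc(OC)c1O
F2 | step 3 | methyl (E)-4-O-acetylsinapate | COC(=O)/C=C/c1cc(OC)c(OC(C)=O)c(OC)c1
F3 | step 3 | rac-dimethyl (1R*,2R*,3S*,4S*)-3,4-bis(4-acetoxy-3,5-dimethoxyphenyl)cyclobutane-1,2-dicarboxylate (one enantiomer drawn) | COC(=O)[C@H]1[C@H](C(=O)OC)[C@@H](c2cc(OC)c(OC(C)=O)c(OC)c2)[C@@H]1c3cc(OC)c(OC(C)=O)c(OC)c3
F4 | step 3 | [(1S,2S,3R,4R)-3,4-bis(4-hydroxy-3,5-dimethoxyphenyl)cyclobutane-1,2-diyl]dimethanol (mirror image of 6) | OC[C@@H]1[C@@H](CO)[C@H](c2cc(OC)c(O)c(OC)c2)[C@H]1c3cc(OC)c(O)c(OC)c3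
F5 | step 4 | dimethyl (1R,2R,3S,4S)-3,4-bis(4-hydroxy-3,5-dimethoxyphenyl)cyclobutane-1,2-dicarboxylate | COC(=O)[C@H]1[C@H](C(=O)OC)[C@@H](c2cc(OC)c(O)c(OC)c2)[C@@H]1c3cc(OC)c(O)c(OC)c3
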